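The numbers in the tables stem from a simulated flask for an exercise.

Late times come first: we want to know where the starting complex stops.

- north-west: starting complex 1 M; incoming ligand 1.5 M; scavenger 1.8 M; run made earlier
- flask: starting complex 1.5 M; incoming ligand 1.50 M; scavenger 1.80 M; time 15 min

north-west run (percent of the starting complex charged)

| time / min | starting complex / % | complex with two exchanged / % |
|---|---|---|
| 1.00 | 85.3 | 0.8 |
| 3.00 | 69.6 | 0.9 |
| 6.00 | 55.4 | 3.0 |
| 8.00 | 53.0 | 1.6 |
| 12.0 | 47.6 | 3.7 |

(scatter of a reading: 1 percentage point)

- part of the starting complex that has reacted at 15 min
- share of the unused incoming ligand that is free and not bound as idle adduct, at 15 min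

- the analysis behind the earlier runs scatters by 1 percentage point, standard deviation
- the earlier runs do not show how much of incoming ligand is bound; that part of a forecast is a guess

1. Fast rung. The first north-west reading, at 1.00 min, implies an apparent half-life of 4.36 min for the starting complex.

2. Slow rung. The north-west readings from 8.00 min to 12.0 min imply an apparent half-life of 25.8 min, which is 5.92 times longer. This carries the scatter of the readings.

3. End. The 3.00 min from the last north-west reading to the asked time are shorter than that late half-life, so we neglect them. As our estimate, we take the north-west conversion at the asked time as 52.4%, from its last reading.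

4. Our rule, an assumption. Conversion may not follow the charged ratio [incoming ligand]/[starting complex] at all, if incoming ligand is plentiful, or may follow it directly, if incoming ligand is the limiting reagent. We cannot tell which holds, so in logarithms we take the middle: the power one half, with scavenger and time held. We define the stall number as conversion divided by the square root of the charged ratio: 0.428.

5. This flask. Its ratio is 1.00, so we expect 42.8%.

The forecast gives 48% reacted, above our figure, and 13% free, adding “this is a guess and reversibility could raise it”.

The flask gives 43.6% reacted and 59.4% free.

    starting complex + incoming ligand ⇌ leaving ligand + complex with one exchanged (K = 0.177, k = 0.112 L mol⁻¹ min⁻¹)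
    complex with one exchanged + incoming ligand ⇌ leaving ligand + complex with two exchanged (K = 0.510, k = 0.0642 L mol⁻¹ min⁻¹)
    complex with two exchanged + incoming ligand ⇌ leaving ligand + complex with three exchanged (K = 2.90, k = 0.794 L mol⁻¹ min⁻¹)
    leaving ligand + incoming ligand ⇌ idle adduct, settled at all times (K = 9.00 L mol⁻¹)
    scavenger + leaving ligand → scavenged by-product (k = 0.454 L mol⁻¹ min⁻¹)

At the end of this flask, a smaller part of the charged incoming ligand remains unbound, 21%, than of the charged starting complex, 56%. The stall number put on this flask falls 0.86 percentage points short of the result.

For the neighbour flask with 0.60 M of starting complex, the stall number gives 67.6%. The computed result there is 66.1%.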